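Numbering: ring C1 (C=O)–C2–C3–C4 (CH3)=C5–C6 (O)–C7–C8 (OAc)–C9–C10 (=C14H2); lactone C7=C11–C12(=O)–O–C6, with C13 (CH2OAc) on C11.
Enabling feature: C6 is the γ-carbon of the five-membered C6–C7=C11–C12–O butenolide, and its α-carbon C11 is blocked by C13. Loss of H-6 gives a flat, aromatic 2-oxidofuran whose only open carbon terminus is C6, next to alkenyl C5.
Cuts: first C5–C6 (ten-membered ring), then C1–C10, C8–C9 and C7–C8 in the west, and C3–C4 in the C1–C5 piece. The lactone is traced back to a 2-silylfuran.
Forward: furan-3-ylmethanol carries the five-membered ring from the start. C8, then C9/C10/C14, then C1–C5 are attached, silicon-directed photooxygenation and reduction turn the furan into the butenolide, and the ten-membered ring closes after that.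
Stereochemistry: C8 (S) comes from a reagent-controlled 2-bromoallylboration. The 4Z alkene comes from syn-carbocupration of propyne and is carried with retention through iodinolysis and oxidative addition. C6 (R) is reached by equilibration through the furanolate under control of C8.

Key step: step 15

Abbreviation: TBS = tert-butyldimethylsilyl, TBSO = its ether oxygen.
Assumption: the (S,S)-diazaborolidine is taken to deliver the 2-bromoallyl group to the Si face of the furan aldehyde, by analogy with the (R)-carbinols expected from its (R,R)-antipode and aromatic aldehydes. If the sense were opposite, the antipodal controller would be used with no other change.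
Assumption: (6R) is taken to be the more stable C6 epimer of the (8S,4Z)-macrocycle, because the target itself carries the same epimerisable H-6.

Step 1
Reactants: 1 furan-3-ylmethanol
Product: 2 tert-butyl(furan-3-ylmethoxy)dimethylsilane
Conditions: TBSCl, imidazole, DMF, 0 °C → rt
Reagents that add atoms: TBSCl CC(C)(C)[Si](C)(C)Cl
Why: Imidazole-promoted silylation of an unhindered primary alcohol is routine and places the silicon that is moved to carbon in the next step.

Step 2
Reactants: 2 tert-butyl(furan-3-ylmethoxy)dimethylsilane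
Product: 4 [2-(tert-butyldimethylsilyl)furan-3-yl]methanol, via 2-lithiofuran 3 (not isolated)
Conditions: n-BuLi, HMPA, THF, −78 → 0 °C; H2O
Reagents that add atoms: none
Why: Lithiation at the α-position beside the silyloxymethyl arm triggers a 1,4 O→C silyl shift (retro-Brook rearrangement), a known entry to 2-silyl-3-(hydroxymethyl)furans that puts silicon on the future C12.

Step 3
Reactants: 4 [2-(tert-butyldimethylsilyl)furan-3-yl]methanol
Product: 6 5-(tert-butyldimethylsilyl)-4-(hydroxymethyl)furan-3-carbaldehyde, via dilithio species 5 (not isolated)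
Conditions: n-BuLi (2.2 equiv), DME, 0 °C; DMF, −78 °C → rt; H2O
Reagents that add atoms: DMF CN(C)C=O
Why: With C2 blocked by silicon, the lithium alkoxide steers a directed ortho-lithiation to C4, as is known for this furan, and formylation with DMF makes the C7–C8 bond.

Step 4
Reactants: 6 5-(tert-butyldimethylsilyl)-4-(hydroxymethyl)furan-3-carbaldehyde
Product: 7 5-(tert-butyldimethylsilyl)-4-[(tert-butyldimethylsilyloxy)methyl]furan-3-carbaldehyde
Conditions: TBSCl, imidazole, CH2Cl2, rt
Reagents that add atoms: TBSCl CC(C)(C)[Si](C)(C)Cl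
Why: Routine silylation caps the C13 oxygen with a group that is a poor leaving group and that falls together with the C8 ether at the end.

Step 5
Reactants: 8 2,3-dibromopropene
Product: 9 (2-bromoallyl)tributylstannane
Conditions: Bu3SnH, LDA, THF, −78 → 0 °C; then 8, −78 °C
Reagents that add atoms: tributyltin hydride CCCC[SnH](CCCC)CCCC
Why: Tributylstannyllithium displaces the allylic bromide (SN2 or SN2', same product), while the vinylic bromide is inert at −78 °C.

Step 6
Reactants: 7 5-(tert-butyldimethylsilyl)-4-[(tert-butyldimethylsilyloxy)methyl]furan-3-carbaldehyde, 9 (2-bromoallyl)tributylstannane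
Product: 11 (1S)-3-bromo-1-{5-(tert-butyldimethylsilyl)-4-[(tert-butyldimethylsilyloxy)methyl]furan-3-yl}but-3-en-1-ol, via allylborane 10 (not isolated)
Conditions: (S,S)-TsNHCH(Ph)CH(Ph)NHTs, BBr3, CH2Cl2, 0 → 23 °C, evaporate; 9, CH2Cl2, 23 °C; 7, −78 °C; pH 7 buffer
Reagents that add atoms: none
Why: This is a diazaborolidine-controlled enantioselective 2-haloallylboration, in which Sn→B exchange gives the C2-symmetric allylborane 10 and a closed chair transition state delivers the allyl terminus to the Si face of the aromatic-type aldehyde, forming C8–C9 and setting C8 as S.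

Step 7
Reactants: 11 (1S)-3-bromo-1-{5-(tert-butyldimethylsilyl)-4-[(tert-butyldimethylsilyloxy)methyl]furan-3-yl}but-3-en-1-ol
Product: 12 O-TBS ether of 11 (8S)
Conditions: TBSOTf, 2,6-lutidine, CH2Cl2, 0 °C
Reagents that add atoms: TBSOTf CC(C)(C)[Si](C)(C)OS(=O)(=O)C(F)(F)F
Why: Silyl triflate with a hindered base silylates the crowded secondary furyl carbinol without ionising it, so C8 is untouched.

Step 8
Reactants: 13 2-(2-bromoethyl)-1,3-dioxolane, 14 propyne
Product: 17 2-[(3Z)-4-iodo-3-methylbut-3-en-1-yl]-1,3-dioxolane, via Grignard reagent 15 (not isolated), via alkenylcopper 16 (not isolated)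
Conditions: Mg, THF, 25 °C; CuBr·SMe2, Et2O–SMe2, −45 °C; propyne, −25 °C; I2, THF, −78 → 0 °C
Reagents that add atoms: iodine II
Why: In the Normant carbocupration the alkylcopper adds syn across propyne with the new C3–C4 bond at the internal carbon and copper at the terminus, and iodinolysis with retention leaves iodine cis to the chain (Z).

Step 9
Reactants: 17 2-[(3Z)-4-iodo-3-methylbut-3-en-1-yl]-1,3-dioxolane
Product: 18 (4Z)-5-iodo-4-methylpent-4-enal
Conditions: 2 M aq HCl, THF, 45 °C
Reagents that add atoms: water O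
Why: Acid-catalysed acetal hydrolysis frees the C1 aldehyde, and the alkenyl iodide is indifferent to dilute acid.

Step 10
Reactants: 12 O-TBS ether of 11 (8S), 18 (4Z)-5-iodo-4-methylpent-4-enal
Product: 21 (1S,7Z)-1-(TBSO)-8-iodo-7-methyl-3-methylidene-1-{5-TBS-4-[(TBSO)methyl]furan-3-yl}oct-7-en-4-ol (C1 epimer mixture), via vinyllithium 19 (not isolated), via vinylmagnesium bromide 20 (not isolated)
Conditions: t-BuLi (2.0 equiv), Et2O, −78 °C; MgBr2·OEt2, −78 °C; 18, −78 → −20 °C; H2O
Reagents that add atoms: none
Why: Bromine–lithium exchange in ether at −78 °C (too cold and too non-polar for a 1,4-silyl shift from O8) is followed by transmetalation to magnesium, which prevents metal–iodine exchange with C5–I, and 1,2-addition to the aldehyde makes C10–C1; the C1 carbinol centre is erased in step 11.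

Step 11
Reactants: 21 (1S,7Z)-1-(TBSO)-8-iodo-7-methyl-3-methylidene-1-{5-TBS-4-[(TBSO)methyl]furan-3-yl}oct-7-en-4-ol (C1 epimer mixture)
Product: 22 (1S,7Z)-1-(TBSO)-8-iodo-7-methyl-3-methylidene-1-{5-TBS-4-[(TBSO)methyl]furan-3-yl}oct-7-en-4-one
Conditions: Dess–Martin periodinane, CH2Cl2, 0 °C → rt
Reagents that add atoms: none
Why: Dess–Martin oxidation of the allylic alcohol is neutral and fast and leaves furan, silyl groups and alkenyl iodide alone, merging both C1 epimers into one α-methylene ketone.

Step 12
Reactants: 22 (1S,7Z)-1-(TBSO)-8-iodo-7-methyl-3-methylidene-1-{5-TBS-4-[(TBSO)methyl]furan-3-yl}oct-7-en-4-one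
Product: 23 ethylene ketal of 22
Conditions: (TMSOCH2)2 (5 equiv), TMSOTf (5 mol %), CH2Cl2, −78 °C; pyridine quench
Reagents that add atoms: 1,2-bis(trimethylsilyloxy)ethane C[Si](C)(C)OCCO[Si](C)(C)C
Why: The aprotic Noyori ketalisation converts enones at −78 °C without conjugate addition or alkene migration, and the excess silyl glycol at low temperature should outrun any attack of the furan on the activated enone.

Step 13
Reactants: 23 ethylene ketal of 22
Product: 26 4-[(1S,7Z)-1-(TBSO)-4,4-ethylenedioxy-8-iodo-7-methyl-3-methylideneoct-7-enyl]-5-hydroxy-3-[(TBSO)methyl]furan-2(5H)-one (C6 epimer mixture), via endoperoxide 24 (not isolated), via silyl ester 25 (not isolated)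
Conditions: O2, tetraphenylporphyrin (cat.), visible light, CH2Cl2, −78 °C; then H2O, SiO2
Reagents that add atoms: oxygen O=O
Why: Singlet oxygen adds [4+2] to the electron-rich silylfuran far faster than it attacks the two hindered or halogenated alkenes, and the silicon shift in 24 makes the silyl-bearing carbon C12 the carboxyl carbon, fixing the lactone regiochemistry (silylfuran photooxygenation).

Step 14
Reactants: 26 4-[(1S,7Z)-1-(TBSO)-4,4-ethylenedioxy-8-iodo-7-methyl-3-methylideneoct-7-enyl]-5-hydroxy-3-[(TBSO)methyl]furan-2(5H)-one (C6 epimer mixture)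
Product: 28 4-[(1S,7Z)-1-(TBSO)-4,4-ethylenedioxy-8-iodo-7-methyl-3-methylideneoct-7-enyl]-3-[(TBSO)methyl]furan-2(5H)-one, via hydroxy acid 27 (not isolated)
Conditions: NaBH4, MeOH–THF, 0 °C; 0.5 M HCl to pH 4, 0 °C
Reagents that add atoms: none
Why: Borohydride reduces the ring-opened formyl carboxylate tautomer of the lactol, and the cis-disposed hydroxy acid lactonises on mild acidification, the standard passage from a γ-hydroxybutenolide to a butenolide; the ketal shields C1.

Step 15
Reactants: 28 4-[(1S,7Z)-1-(TBSO)-4,4-ethylenedioxy-8-iodo-7-methyl-3-methylideneoct-7-enyl]-3-[(TBSO)methyl]furan-2(5H)-one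
Product: 33 (4Z,6R,8S)-8,13-bis(TBSO)-1,1-ethylenedioxygermacra-4,7(11),10(14)-trien-12,6-olide, via alkenylpalladium iodide 29 (not isolated), via palladium furanolate 30 (not isolated), via C6 epimer 31 (not isolated), via caesium furanolate 32 (not isolated)
Conditions: Pd2(dba)3 (10 mol %), Xantphos (22 mol %), Cs2CO3 (3 equiv), toluene–t-AmOH (10:1), 80 °C, 28 added by syringe pump (final 1 mM), then held at 80 °C
Reagents that add atoms: none
Why: Proposed new method: Pd(0) inserts into the C5–I bond with retention of the Z geometry (29), carbonate reversibly deprotonates the butenolide CH2 (C6) to the aromatic 2-oxidofuran, the furanolate displaces iodide on palladium (30), and C(sp2)–C(sp3) reductive elimination forges C5–C6. The closest known reaction types are the intermolecular palladium-catalysed γ-arylation of butenolide dienolates under weak carbonate or phosphate base and the intramolecular α-alkenylation of ketone enolates with alkenyl halides, but an alkenyl halide has not been joined to a furanolate and no medium ring has been closed this way. The ten-membered carbocycle closes end to end by reductive elimination from the eleven-membered C5–Pd–C6 palladacycle under pseudo-high dilution, helped by three turn elements (the Z-alkene, the flat butenolide and the fully substituted ketal carbon C1). C6 is not fixed in the bond-forming event, because H-6 of the product is doubly allylic and γ to the lactone carbonyl, so 31 and 33 interconvert through the planar furanolate 32 under the same base with t-AmOH as proton shuttle, and the C8 silyloxy stereocentre together with the transannular strain of the Z-configured ring decides the outcome, which should favour 6R, with low-temperature kinetic protonation of 32 as a second handle. Coupling at γ rather than α is secured by C13, which makes C11 fully substituted, and Michael closure of C6 onto C14 is impossible while C1 is a ketal. Coupling must also beat 6-exo carbopalladation of C10=C14 and E1cB loss of the C13 oxygen: the first would have to build a quaternary C10 beside the quaternary ketal carbon and is further disfavoured by the chelating wide-bite-angle ligand in a non-polar medium, and the second is held back by the poor silyloxide leaving group and the low standing concentration of furanolate under a weak heterogeneous base.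

Step 16
Reactants: 33 (4Z,6R,8S)-8,13-bis(TBSO)-1,1-ethylenedioxygermacra-4,7(11),10(14)-trien-12,6-olide
Product: 34 (4Z,6R,8S)-1,1-ethylenedioxy-8,13-dihydroxygermacra-4,7(11),10(14)-trien-12,6-olide
Conditions: HF·pyridine, excess pyridine, THF, 0 °C → rt; aq NaHCO3
Reagents that add atoms: none
Why: Buffered anhydrous fluoride-mediated desilylation removes both TBS ethers without base strong enough to touch H-6 and without water to hydrolyse the ketal.

Step 17
Reactants: 34 (4Z,6R,8S)-1,1-ethylenedioxy-8,13-dihydroxygermacra-4,7(11),10(14)-trien-12,6-olide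
Product: 35 (4Z,6R,8S)-8,13-diacetoxy-1,1-ethylenedioxygermacra-4,7(11),10(14)-trien-12,6-olide
Conditions: Ac2O, pyridine, DMAP (cat.), CH2Cl2, 0 °C
Reagents that add atoms: acetic anhydride CC(=O)OC(C)=O
Why: Standard DMAP-catalysed acylation esterifies both alcohols while the ketal still keeps the Michael acceptor hidden from the amines, and pyridine is too weak a base to start epimerisation at C6 or E1cB loss of the new C13 acetate.

Step 18
Reactants: 35 (4Z,6R,8S)-8,13-diacetoxy-1,1-ethylenedioxygermacra-4,7(11),10(14)-trien-12,6-olide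
Product: 36 (4Z,6R,8S)-8,13-diacetoxy-1-oxogermacra-4,7(11),10(14)-trien-12,6-olide (target CNP0239761.1)
Conditions: PPTS (cat.), acetone–H2O (9:1), rt → 40 °C
Reagents that add atoms: water O
Why: Mild acid-catalysed hydrolysis of the allylic ketal, which ionises easily through a vinyl-stabilised oxocarbenium ion, spares acetates and lactone and reveals the base-sensitive α-methylene ketone only in the last, acidic operation.

Compound list
1 | furan-3-ylmethanol | OCc1ccoc1 | starting material
2 | tert-butyl(furan-3-ylmethoxy)dimethylsilane | CC(C)(C)[Si](C)(C)OCc1ccoc1 | intermediate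
3 | 2-lithio derivative of 2 | [Li]c1occc1CO[Si](C)(C)C(C)(C)C | intermediate
4 | [2-(tert-butyldimethylsilyl)furan-3-yl]methanol | OCc1ccoc1[Si](C)(C)C(C)(C)C | intermediate
5 | O,C4-dilithio derivative of 4 | [Li]OCc1c([Li])coc1[Si](C)(C)C(C)(C)C | intermediate
6 | 5-(tert-butyldimethylsilyl)-4-(hydroxymethyl)furan-3-carbaldehyde | O=Cc1coc([Si](C)(C)C(C)(C)C)c1CO | intermediate
7 | 5-(tert-butyldimethylsilyl)-4-[(tert-butyldimethylsilyloxy)methyl]furan-3-carbaldehyde | O=Cc1coc([Si](C)(C)C(C)(C)C)c1CO[Si](C)(C)C(C)(C)C | intermediate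
8 | 2,3-dibromopropene | C=C(Br)CBr | starting material
9 | (2-bromoallyl)tributylstannane | C=C(Br)C[Sn](CCCC)(CCCC)CCCC | intermediate
10 | (4S,5S)-2-(2-bromoallyl)-4,5-diphenyl-1,3-ditosyl-1,3,2-diazaborolidine | C=C(Br)CB1N(S(=O)(=O)c2ccc(C)cc2)[C@@H](c2ccccc2)[C@H](c2ccccc2)N1S(=O)(=O)c1ccc(C)cc1 | intermediate
11 | (1S)-3-bromo-1-{5-TBS-4-[(TBSO)methyl]furan-3-yl}but-3-en-1-ol | C=C(Br)C[C@H](O)c1coc([Si](C)(C)C(C)(C)C)c1CO[Si](C)(C)C(C)(C)C | intermediate
12 | O-TBS ether of 11 (8S) | C=C(Br)C[C@H](O[Si](C)(C)C(C)(C)C)c1coc([Si](C)(C)C(C)(C)C)c1CO[Si](C)(C)C(C)(C)C | intermediate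
13 | 2-(2-bromoethyl)-1,3-dioxolane | BrCCC1OCCO1 | starting material
14 | propyne | CC#C | starting material
15 | [2-(1,3-dioxolan-2-yl)ethyl]magnesium bromide | Br[Mg]CCC1OCCO1 | intermediate
16 | (Z)-alkenylcopper, copper cis to the chain | C1(CC/C(C)=C\[Cu])OCCO1 | intermediate
17 | 2-[(3Z)-4-iodo-3-methylbut-3-en-1-yl]-1,3-dioxolane | C1(CC/C(C)=C\I)OCCO1 | intermediate
18 | (4Z)-5-iodo-4-methylpent-4-enal | O=CCC/C(C)=C\I | intermediate
19 | C10 vinyllithium from 12 | C=C([Li])C[C@H](O[Si](C)(C)C(C)(C)C)c1coc([Si](C)(C)C(C)(C)C)c1CO[Si](C)(C)C(C)(C)C | intermediate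
20 | C10 vinylmagnesium bromide from 19 | C=C([Mg]Br)C[C@H](O[Si](C)(C)C(C)(C)C)c1coc([Si](C)(C)C(C)(C)C)c1CO[Si](C)(C)C(C)(C)C | intermediate
21 | furan allylic alcohol, 8S, 4Z, C1 epimer mixture | C=C(C[C@H](O[Si](C)(C)C(C)(C)C)c1coc([Si](C)(C)C(C)(C)C)c1CO[Si](C)(C)C(C)(C)C)C(O)CC/C(C)=C\I | intermediate
22 | furan α-methylene ketone, 8S, 4Z | C=C(C[C@H](O[Si](C)(C)C(C)(C)C)c1coc([Si](C)(C)C(C)(C)C)c1CO[Si](C)(C)C(C)(C)C)C(=O)CC/C(C)=C\I | intermediate
23 | ethylene ketal of 22 | C=C(C[C@H](O[Si](C)(C)C(C)(C)C)c1coc([Si](C)(C)C(C)(C)C)c1CO[Si](C)(C)C(C)(C)C)C1(CC/C(C)=C\I)OCCO1 | intermediate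
24 | furan endoperoxide (2,3,7-trioxabicyclo[2.2.1]heptene, facial mixture) | C=C(C[C@H](O[Si](C)(C)C(C)(C)C)C1=C(CO[Si](C)(C)C(C)(C)C)C2([Si](C)(C)C(C)(C)C)OOC1O2)C1(CC/C(C)=C\I)OCCO1 | intermediate
25 | TBS ester of the (Z)-formyl acrylic acid | C=C(C[C@H](O[Si](C)(C)C(C)(C)C)/C(C=O)=C(\CO[Si](C)(C)C(C)(C)C)C(=O)O[Si](C)(C)C(C)(C)C)C1(CC/C(C)=C\I)OCCO1 | intermediate
26 | γ-hydroxybutenolide, 8S, 4Z, C6 epimer mixture | C=C(C[C@H](O[Si](C)(C)C(C)(C)C)C1=C(CO[Si](C)(C)C(C)(C)C)C(=O)OC1O)C1(CC/C(C)=C\I)OCCO1 | intermediate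
27 | seco hydroxy acid (C6H2OH cis to C12O2H) | C=C(C[C@H](O[Si](C)(C)C(C)(C)C)/C(CO)=C(\CO[Si](C)(C)C(C)(C)C)C(=O)O)C1(CC/C(C)=C\I)OCCO1 | intermediate
28 | γ-unsubstituted butenolide, cyclisation precursor, 8S, Z-alkenyl iodide | C=C(C[C@H](O[Si](C)(C)C(C)(C)C)C1=C(CO[Si](C)(C)C(C)(C)C)C(=O)OC1)C1(CC/C(C)=C\I)OCCO1 | intermediate
29 | alkenylpalladium(II) iodide from 28 (phosphine omitted) | C=C(C[C@H](O[Si](C)(C)C(C)(C)C)C1=C(CO[Si](C)(C)C(C)(C)C)C(=O)OC1)C1(CC/C(C)=C\[Pd]I)OCCO1 | intermediate
30 | eleven-membered palladacycle, C6-bound furanolate form (phosphine omitted) | C=C1C[C@H](O[Si](C)(C)C(C)(C)C)C2=C(CO[Si](C)(C)C(C)(C)C)C(=O)OC2[Pd]/C=C(/C)CCC13OCCO3 | intermediate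
31 | (4Z,6S,8S)-epimer of 33 | C=C1C[C@H](O[Si](C)(C)C(C)(C)C)C2=C(CO[Si](C)(C)C(C)(C)C)C(=O)O[C@H]2/C=C(/C)CCC13OCCO3 | intermediate
32 | caesium 2-oxidofuran of the macrocycle | [Cs+].[O-]c1oc2/C=C(/C)CCC3(OCCO3)C(=C)C[C@H](O[Si](C)(C)C(C)(C)C)c2c1CO[Si](C)(C)C(C)(C)C | intermediate
33 | (4Z,6R,8S)-8,13-bis(TBSO)-1,1-ethylenedioxygermacra-4,7(11),10(14)-trien-12,6-olide | C=C1C[C@H](O[Si](C)(C)C(C)(C)C)C2=C(CO[Si](C)(C)C(C)(C)C)C(=O)O[C@@H]2/C=C(/C)CCC13OCCO3 | intermediate
34 | (4Z,6R,8S)-1,1-ethylenedioxy-8,13-dihydroxygermacra-4,7(11),10(14)-trien-12,6-olide | C=C1C[C@H](O)C2=C(CO)C(=O)O[C@@H]2/C=C(/C)CCC13OCCO3 | intermediate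
35 | (4Z,6R,8S)-8,13-diacetoxy-1,1-ethylenedioxygermacra-4,7(11),10(14)-trien-12,6-olide | C=C1C[C@H](OC(C)=O)C2=C(COC(C)=O)C(=O)O[C@@H]2/C=C(/C)CCC13OCCO3 | intermediate
36 | (4Z,6R,8S)-8,13-diacetoxy-1-oxogermacra-4,7(11),10(14)-trien-12,6-olide | C=C1C[C@H](OC(C)=O)C2=C(COC(C)=O)C(=O)O[C@@H]2/C=C(/C)CCC1=O | target

Total step count: 18. Longest linear sequence: 15 steps (1–4, 6, 7, 10–18). Step 5 and steps 8–9 are side branches.

Steps most likely to fail

Step 15. Several processes could undo the closure:
- Intermolecular coupling could overtake ring closure.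
- The alkenylpalladium could carbopalladate the C10=C14 alkene.
- The furanolate could expel the C13 silyloxy group.
- Pd(0) could ionise the new allylic C6–O bond.
- The equilibrium at C6 could settle on the wrong side.

The fallback forms the same C5–C6 bond by known chemistry. It sets out from lactol 26. TMSCHN2 in toluene–MeOH traps the open tautomer as the methyl (Z)-formyl ester F1. A Nozaki–Hiyama–Kishi macrocyclisation (CrCl2, cat. NiCl2, DMSO–THF, high dilution) then adds C5 to the C6 aldehyde to give the ten-membered hydroxy ester F2. Its C6 alkoxide closes onto the cis-disposed C12 ester. This delivers 33 together with 31, and a short DBU treatment or chromatographic separation of the pair brings the route back at 33.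

Step 12. Three processes threaten it: conjugate addition of the glycol oxygen at C14, attack of the nucleophilic furan position C6 on the Lewis-acid-activated enone, and sluggish ketalisation of the hindered cross-conjugated ketone. The fallback takes the alkene out of play while the ketal is made. It sets out from 22. Benzeneselenol (from PhSeSePh, NaBH4, EtOH–AcOH) adds at C14 to give the β-(phenylselanyl) ketone F3 as C10 epimers. The now saturated ketone is ketalised under the same silyl glycol conditions to the selanyl ketal F4. One equivalent of mCPBA at −78 °C gives the selenoxide F5, which on warming with i-Pr2NEt undergoes syn-elimination through its only β-hydrogen (H-10). This restores C10=C14 and rejoins the route at 23.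

Step 6. The risks are incomplete tin–boron exchange with the electron-poor stannane, insufficient facial selectivity on the ortho-crowded aldehyde, and an induction sense opposite to the one assumed. The fallback separates bond formation from stereocontrol. It sets out from 7 and 8. An indium-mediated Barbier reaction in THF–H2O gives the racemic carbinol F6, and Dess–Martin oxidation gives the furyl ketone F7. CBS reduction with (R)-Me-CBS and catecholborane in toluene at −78 °C places hydride as in the aryl alkyl ketone series (aryl large, CH2 small). This gives the (S)-carbinol and returns to the route at 11.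

Further compounds
F1 | step 15 | methyl (Z)-formyl ester, open form of 26 | C=C(C[C@H](O[Si](C)(C)C(C)(C)C)/C(C=O)=C(\CO[Si](C)(C)C(C)(C)C)C(=O)OC)C1(CC/C(C)=C\I)OCCO1
F2 | step 15 | ten-membered C6 hydroxy ester (C6 epimers) | C=C1C[C@H](O[Si](C)(C)C(C)(C)C)/C(=C(\CO[Si](C)(C)C(C)(C)C)C(=O)OC)C(O)/C=C(/C)CCC12OCCO2
F3 | step 12 | β-(phenylselanyl) ketone from 22 (C10 epimers) | O=C(CC/C(C)=C\I)C(C[Se]c1ccccc1)C[C@H](O[Si](C)(C)C(C)(C)C)c1coc([Si](C)(C)C(C)(C)C)c1CO[Si](C)(C)C(C)(C)C
F4 | step 12 | ethylene ketal of F3 | I\C=C(C)/CCC1(OCCO1)C(C[Se]c1ccccc1)C[C@H](O[Si](C)(C)C(C)(C)C)c1coc([Si](C)(C)C(C)(C)C)c1CO[Si](C)(C)C(C)(C)C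
F5 | step 12 | selenoxide of F4 | I\C=C(C)/CCC1(OCCO1)C(C[Se](=O)c1ccccc1)C[C@H](O[Si](C)(C)C(C)(C)C)c1coc([Si](C)(C)C(C)(C)C)c1CO[Si](C)(C)C(C)(C)C
F6 | step 6 | racemic 3-bromo-1-{5-TBS-4-[(TBSO)methyl]furan-3-yl}but-3-en-1-ol | C=C(Br)CC(O)c1coc([Si](C)(C)C(C)(C)C)c1CO[Si](C)(C)C(C)(C)C
F7 | step 6 | 3-bromo-1-{5-TBS-4-[(TBSO)methyl]furan-3-yl}but-3-en-1-one | C=C(Br)CC(=O)c1coc([Si](C)(C)C(C)(C)C)c1CO[Si](C)(C)C(C)(C)C
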